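The route rests on disconnecting the C3–C3a bond of the pyrrole ring. The feature exploited is that C3a is the only unsubstituted ortho carbon of a 2,4-dibromoaniline ring (its bromines become C5–Br and C7–Br), while C3 is an enamine carbon that can carry an ester as a placeholder for bromine. A palladium-catalysed dehydrogenative C–H/C–H coupling of ethyl (Z)-3-(2,4-dibromoanilino)acrylate, an N-aryl enaminoester made by one aza-Michael addition, forges C3–C3a and closes the pyrrole ring in a single operation. Saponification and ipso-bromodecarboxylation then exchange the C3 ester for the third bromine.

Key step: step 2

Remark: aniline C1, C2(Br), C4(Br) and C6(H) become indole C7a, C7, C5 and C3a; the enaminoester is drawn as its hydrogen-bonded Z isomer, and any E isomer formed alongside should converge on the same indole because the alkene geometry is lost once palladium binds the α-carbon.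

Step 1
Reactants: 1 2,4-dibromoaniline; 2 ethyl propiolate
Product: 3 ethyl (Z)-3-(2,4-dibromoanilino)acrylate
Conditions: 2 (1.5 equiv), EtOH, reflux, 24–48 h
Reagents that add atoms: none
Why: Aza-Michael (conjugate) addition of the aniline nitrogen to the electron-poor alkyne should proceed on heating in a protic solvent that relays the proton, the vinylogous carbamate product being too weakly nucleophilic to add a second time and settling as the Z isomer held by an intramolecular N–H···O=C hydrogen bond, with no stereocentre formed.

Step 2
Reactants: 3 ethyl (Z)-3-(2,4-dibromoanilino)acrylate
Product: 4 ethyl 5,7-dibromo-1H-indole-3-carboxylate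
Conditions: Pd(OAc)2 (10 mol%), Cu(OAc)2 (3 equiv), K2CO3 (3 equiv), DMF, 80 °C, argon
Reagents that add atoms: none
Why: Electrophilic divalent palladium attacks the nucleophilic, ester-bearing α-carbon of the neutral or carbonate-deprotonated enaminoester to give an α-palladated imine, and the metal then cleaves the neighbouring C6–H bond of the aniline ring by acetate- or carbonate-assisted concerted metalation-deprotonation, giving a six-membered azapalladacycle. C–C reductive elimination forms C3–C3a, the resulting 3H-indole tautomerises to the aromatic 1H-indole, and Cu(OAc)2 returns zerovalent palladium to the divalent state. The closest known reaction type is the palladium-catalysed, copper-mediated oxidative cyclization of N-aryl enaminoesters and enaminones to indole-3-carboxylates, a cross-dehydrogenative C–H/C–H coupling in which substrates lacking a substituent at the future C2, as here, are the less common members. The pyrrole ring closes formally in a 5-endo sense, which is feasible because the bond is made by reductive elimination from the six-membered metallacycle and not by direct attack of carbon on carbon, and no stereocentre is created. Regioselectivity is fixed by the substrate, since the other ortho position carries bromine and only C6–H can be metalated, so the bromines must end at C5 and C7. Chemoselectivity for C–H over C–Br cleavage is needed and should be secured by phosphine-free conditions, moderate temperature and a threefold excess of Cu(OAc)2, which keep the concentration of zerovalent palladium too low for oxidative addition into the aryl bromides.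

Step 3
Reactants: 4 ethyl 5,7-dibromo-1H-indole-3-carboxylate
Product: 6 5,7-dibromo-1H-indole-3-carboxylic acid, via sodium 5,7-dibromo-1H-indole-3-carboxylate 5 (not isolated)
Conditions: NaOH (2 M aq, 5 equiv), EtOH, 80 °C; then 1 M HCl, 0 °C, to pH 3
Reagents that add atoms: NaOH, [Na+].[OH-]
Why: Saponification (base-mediated acyl-oxygen ester hydrolysis) of the vinylogous carbamate ester needs heat and excess hydroxide but should leave the unactivated aryl bromides untouched, and acidification in the cold liberates the acid without acid-promoted loss of CO2.

Step 4
Reactants: 6 5,7-dibromo-1H-indole-3-carboxylic acid
Product: 8 3,5,7-tribromo-1H-indole, via 3,5,7-tribromo-3H-indole-3-carboxylic acid 7 (not isolated)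
Conditions: NBS (1.0 equiv), anhydrous DMF, 0 °C to rt, dark
Reagents that add atoms: N-bromosuccinimide, O=C1CCC(=O)N1Br
Why: Ipso-bromodecarboxylation (ionic halodecarboxylation of an electron-rich heteroaryl carboxylic acid) should occur because electrophilic bromine attacks C3, the most nucleophilic carbon of the indole, to give the 3-bromo-3H-indole 7, a β-imino acid that expels CO2 and rearomatises, while the two ring bromines deactivate the benzene ring and one equivalent of NBS at low temperature limits further bromination at C2.

Compound list
1 | 2,4-dibromoaniline | Nc1ccc(Br)cc1Br | starting material
2 | ethyl propiolate | CCOC(=O)C#C | starting material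
3 | ethyl (Z)-3-(2,4-dibromoanilino)acrylate | CCOC(=O)/C=C\Nc1ccc(Br)cc1Br | intermediate
4 | ethyl 5,7-dibromo-1H-indole-3-carboxylate | CCOC(=O)c1c[nH]c2c(Br)cc(Br)cc12 | intermediate
5 | sodium 5,7-dibromo-1H-indole-3-carboxylate (formed in the flask, not isolated) | [Na+].[O-]C(=O)c1c[nH]c2c(Br)cc(Br)cc12 | intermediate
6 | 5,7-dibromo-1H-indole-3-carboxylic acid | OC(=O)c1c[nH]c2c(Br)cc(Br)cc12 | intermediate
7 | rac-3,5,7-tribromo-3H-indole-3-carboxylic acid (transient, not isolated) | OC(=O)C1(Br)C=Nc2c(Br)cc(Br)cc12 | intermediate
8 | 3,5,7-tribromo-1H-indole | Brc1cc(Br)c2[nH]cc(Br)c2c1 | target

Total step count: 4
Longest linear sequence: 4 steps (1 → 3 → 4 → 6 → 8)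

Steps most likely to fail

Step 2. Palladium may reach the zerovalent state faster than it is reoxidised and insert into the ortho C–Br bond, which would lead to Heck-type closure with loss of bromine or to hydrodebromination. Alternatively, C–H palladation of the electron-poor ring may stall, so that the enaminoester hydrolyses or decomposes. The fallback sets out from compound 1 and replaces the dehydrogenative coupling by a redox-neutral closure at a pre-installed iodide. Iodination of 1 at its only free ortho position (ICl, AcOH, rt) should give 2,4-dibromo-6-iodoaniline F1. Conjugate addition of F1 to ethyl propiolate 2 (EtOH or neat, prolonged heating) should give ethyl (Z)-3-(2,4-dibromo-6-iodoanilino)acrylate F2. An intramolecular Heck-type enamine arylation (Pd(OAc)2 5 mol%, K2CO3, DMF, 80 °C, no phosphine) should then engage the C–I bond selectively, since oxidative addition there is far faster than at C–Br. This forms the same C3–C3a bond and returns to the route at compound 4.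

Step 4. Further bromination at C2, or capture of the bromo-3H-indole by adventitious water (oxidation toward an oxindole), may outpace loss of CO2. The fallback sets out from compound 6 and separates the two events. Thermal protodecarboxylation (catalytic K2CO3, EtOH, about 140 °C, sealed vessel) should give 5,7-dibromo-1H-indole F3. Electrophilic C–H bromination at C3 (NBS 1.0 equiv, DMF, 0 °C) is the standard reaction of an indole with a free C3 position and returns to the route at compound 8.

Step 1. Addition of the weakly nucleophilic, ortho-hindered aniline may be too slow, so that conversion stays incomplete while the propiolate oligomerises on long heating. The fallback sets out from compound 1 and uses an acid-catalysed amine exchange (addition–elimination) instead of addition to an alkyne. Treating 1 with ethyl (E)-3-(dimethylamino)acrylate in AcOH at 50 °C should give the enaminoester directly with loss of dimethylamine, because the protonated enamine is a far stronger electrophile than the alkyne. It returns to the route at compound 3, and no compound outside the list is made on this detour (none F0).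

Further compounds
F1 | step 2 | 2,4-dibromo-6-iodoaniline | Nc1c(Br)cc(Br)cc1I
F2 | step 2 | ethyl (Z)-3-(2,4-dibromo-6-iodoanilino)acrylate | CCOC(=O)/C=C\Nc1c(Br)cc(Br)cc1I
F3 | step 4 | 5,7-dibromo-1H-indole | Brc1cc(Br)c2[nH]ccc2c1
F0 | step 1 | none | none
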